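**Plan**

1. Retrosynthesis, in order: Cα=Cβ of the enone (aldol with 4-hydroxyacetophenone); C–OH of the carbinol (back to isopropenyl); O–CH3 at C4; C5–CHO; then O1–C2 and C3–C3a of the dihydrofuran ring together, leaving 2-iodoresorcinol and isoprene.
2. Enabling feature: with the carbinol dehydrated, C3–C2–C(CH3)=CH2 is an isoprene unit whose allylic carbon C2 carries O1, and C3a lies between the oxygen-bearing carbons C4 and C7a of the benzene ring (the carbon between the two equivalent OH groups of a resorcinol). An iodine at C3a therefore gives, by Heck addition to isoprene, an η3-allylpalladium with C2 as internal terminus, and O1–C2 closes as an allylic ether bond.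
3. Forward: the dihydrofuran ring is built first on the resorcinol ring (C3a–C3, then ring closure O1–C2); the OH left at C4 directs formylation to C5 and is then methylated; the isopropenyl group is hydrated; the chalcone chain is joined last.
4. Stereochemistry: the single stereocentre C2 (S) is set in the ring-closing C–O bond formation by the chiral phosphine on palladium and is not touched later; the E alkene arises from the aldol dehydration under thermodynamic control.

Key step: step 1

Assumption: the ligand enantiomer that gives the 2S series is fixed in a first run (chiral HPLC, sign of rotation against known 2-isopropenyl-2,3-dihydrobenzofurans); its mirror image would give 2R.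

**Route**

Step 1
Reactants: 1 iodoresorcinol (2-iodobenzene-1,3-diol); 2 isoprene (2-methylbuta-1,3-diene)
Product: 4 (2S)-2-(prop-1-en-2-yl)-2,3-dihydro-1-benzofuran-4-ol, via allylpalladium iodide 3 (not isolated)
Conditions: Pd2(dba)3 (2.5 mol%), chiral sulfinamide monophosphine ligand of the TY-Phos type (10 mol%, enantiomer leading to 2S), K2CO3 (2 equiv), isoprene (5 equiv), toluene, 60 °C, sealed tube
Reagents that add atoms: none
Why: Zerovalent palladium inserts into the carbon–iodine bond of 1, the aryl group adds to the unsubstituted CH2 terminus of the less substituted double bond of isoprene (this carbon becomes C3), and the allylpalladium 3 so formed, which spans the future C2, the methyl-bearing carbon and the terminal CH2, is attacked at its internal terminus by the neighbouring phenoxide to give the O1–C2 bond and return zerovalent palladium. The closest known reaction type is the Larock heteroannulation of o-halophenols with 1,3-dienes in its enantioselective Heck/Tsuji–Trost form, which is established for isoprene and gives 2-isopropenyl-2,3-dihydrobenzofurans. The oxygen ring closes in the 5-exo mode (O1 attacks the allyl carbon next to the benzylic CH2 and the other two allyl carbons stay outside the ring as the isopropenyl group; the 7-endo closure at the far CH2 is not competitive). C2 is the only new stereocentre and is set in this C–O bond formation under control of the chiral phosphine on palladium, the diastereomeric allyl complexes being able to equilibrate by η3–η1–η3 isomerisation through the unsubstituted terminus, so that the ligand enantiomer decides for 2S. The step needs regioselective insertion of the diene and ring closure at one oxygen only: the steric difference between the two double bonds of isoprene secures the first, and the twofold symmetry of 1 makes the two hydroxyl groups equivalent, so that closure through either gives the same product and leaves one free OH (the later C4–O) to direct the next step.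

Step 2
Reactants: 4 (2S)-2-(prop-1-en-2-yl)-2,3-dihydro-1-benzofuran-4-ol
Product: 6 (2S)-4-hydroxy-2-(prop-1-en-2-yl)-2,3-dihydro-1-benzofuran-5-carbaldehyde, via hydroxymethylphenol 5 (not isolated)
Conditions: MgCl2 (2 equiv), Et3N (4 equiv), paraformaldehyde (6 equiv), MeCN, reflux; then cold 1 M HCl
Reagents that add atoms: formaldehyde, used as paraformaldehyde (C=O)
Why: Magnesium-mediated ortho-formylation of a phenol (Casnati–Skattebøl reaction): the magnesium phenoxide delivers formaldehyde only to the free ortho position C5 (the other ortho carbon, C3a, is substituted), and the hydroxymethyl compound 5 is oxidised in the flask by hydride transfer to a second formaldehyde; MgCl2 and Et3N are not consumed and the allyl aryl ether, the alkene and C2 are not affected.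

Step 3
Reactants: 6 (2S)-4-hydroxy-2-(prop-1-en-2-yl)-2,3-dihydro-1-benzofuran-5-carbaldehyde
Product: 7 (2S)-4-methoxy-2-(prop-1-en-2-yl)-2,3-dihydro-1-benzofuran-5-carbaldehyde
Conditions: MeI (1.5 equiv), K2CO3 (2 equiv), DMF, 40 °C
Reagents that add atoms: iodomethane (CI)
Why: Williamson ether synthesis on the hydrogen-bonded phenol of a salicylaldehyde, a standard methylation under carbonate in DMF that leaves the aldehyde, the alkene and the configuration at C2 unchanged.

Step 4
Reactants: 7 (2S)-4-methoxy-2-(prop-1-en-2-yl)-2,3-dihydro-1-benzofuran-5-carbaldehyde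
Product: 9 (2S)-2-(2-hydroxypropan-2-yl)-4-methoxy-2,3-dihydro-1-benzofuran-5-carbaldehyde, via tertiary hydroperoxide 8 (not isolated)
Conditions: Co(acac)2 (20 mol%), PhSiH3 (2 equiv), O2 (1 atm), THF, rt; then PPh3
Reagents that add atoms: dioxygen (O=O)
Why: Mukaiyama hydration: hydrogen-atom transfer from a cobalt hydride to the electron-rich 1,1-disubstituted alkene gives the tertiary radical (Markovnikov sense), which should be captured by O2 much faster than it can fragment or than the silane can reduce the aryl aldehyde, and PPh3 reduces hydroperoxide 8 to the alcohol; C2 is not involved and keeps its configuration.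

Step 5
Reactants: 9 (2S)-2-(2-hydroxypropan-2-yl)-4-methoxy-2,3-dihydro-1-benzofuran-5-carbaldehyde; 10 p-hydroxyacetophenone (1-(4-hydroxyphenyl)ethan-1-one)
Product: 12 (2E)-3-[(2S)-2-(2-hydroxypropan-2-yl)-4-methoxy-2,3-dihydro-1-benzofuran-5-yl]-1-(4-hydroxyphenyl)prop-2-en-1-one, via aldol adduct 11 (not isolated)
Conditions: KOH (50% aq., excess), EtOH, rt; then dilute HCl to pH 5 at 0 °C
Reagents that add atoms: none
Why: Claisen–Schmidt condensation (crossed aldol): the enolate of 10 adds to the non-enolisable aldehyde 9 and aldol 11 loses water by E1cB to the conjugated enone with the thermodynamically favoured E geometry; KOH acts as base only, and the tertiary alcohol, the aryl ethers and the non-acidic C2 centre are stable to it.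

**Compound list**

1 | 2-iodobenzene-1,3-diol (2-iodoresorcinol) | Oc1cccc(O)c1I | starting material
2 | 2-methylbuta-1,3-diene (isoprene) | C=CC(C)=C | starting material
3 | allylpalladium iodide from 1 and 2, drawn in its η1 form at the future C2, phosphine omitted (not isolated) | Oc1cccc(O)c1CC([Pd]I)C(C)=C | intermediate
4 | (2S)-2-(prop-1-en-2-yl)-2,3-dihydro-1-benzofuran-4-ol | Oc1cccc2c1C[C@@H](C(C)=C)O2 | intermediate
5 | (2S)-5-(hydroxymethyl)-2-(prop-1-en-2-yl)-2,3-dihydro-1-benzofuran-4-ol, formed as its magnesium salt (not isolated) | OCc1ccc2c(c1O)C[C@@H](C(C)=C)O2 | intermediate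
6 | (2S)-4-hydroxy-2-(prop-1-en-2-yl)-2,3-dihydro-1-benzofuran-5-carbaldehyde | O=Cc1ccc2c(c1O)C[C@@H](C(C)=C)O2 | intermediate
7 | (2S)-4-methoxy-2-(prop-1-en-2-yl)-2,3-dihydro-1-benzofuran-5-carbaldehyde | COc1c(C=O)ccc2c1C[C@@H](C(C)=C)O2 | intermediate
8 | (2S)-2-(2-hydroperoxypropan-2-yl)-4-methoxy-2,3-dihydro-1-benzofuran-5-carbaldehyde (not isolated) | COc1c(C=O)ccc2c1C[C@@H](C(C)(C)OO)O2 | intermediate
9 | (2S)-2-(2-hydroxypropan-2-yl)-4-methoxy-2,3-dihydro-1-benzofuran-5-carbaldehyde | COc1c(C=O)ccc2c1C[C@@H](C(C)(C)O)O2 | intermediate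
10 | 1-(4-hydroxyphenyl)ethan-1-one (4-hydroxyacetophenone) | CC(=O)c1ccc(O)cc1 | starting material
11 | 3-hydroxy-3-[(2S)-2-(2-hydroxypropan-2-yl)-4-methoxy-2,3-dihydro-1-benzofuran-5-yl]-1-(4-hydroxyphenyl)propan-1-one, both epimers at the new carbinol carbon (not isolated) | COc1c(C(O)CC(=O)c3ccc(O)cc3)ccc2c1C[C@@H](C(C)(C)O)O2 | intermediate
12 | (2E)-3-[(2S)-2-(2-hydroxypropan-2-yl)-4-methoxy-2,3-dihydro-1-benzofuran-5-yl]-1-(4-hydroxyphenyl)prop-2-en-1-one | COc1c(/C=C/C(=O)c2ccc(O)cc2)ccc2c1C[C@@H](C(C)(C)O)O2 | target

**Step count and risks**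

Total step count: 5. Longest linear sequence: 5 steps (1 to 12).

Steps most likely to fail:

Step 1. The enantioselectivity may be insufficient with this electron-rich aryl iodide that carries two ortho substituents (slow oxidative addition and insertion, loss of ligand control in the C–O bond formation), or the diene may insert with the wrong regiochemistry. The fallback sets out from 1 and comes back at 9; the stereocentre is set by a reagent-controlled epoxidation and the ring is closed by epoxide opening instead. Stille coupling of 1 with tributyl(3-methylbut-2-en-1-yl)stannane (Pd(PPh3)4, DMF, 90 °C) should give 2-(3-methylbut-2-en-1-yl)benzene-1,3-diol F1, and acetylation (Ac2O, pyridine) gives 2-(3-methylbut-2-en-1-yl)-1,3-phenylene diacetate F2. Shi epoxidation (D-fructose-derived ketone, Oxone, K2CO3 buffer, MeCN–dimethoxymethane–H2O, 0 °C) should give 2-{[(2R)-3,3-dimethyloxiran-2-yl]methyl}-1,3-phenylene diacetate F3. K2CO3 in MeOH removes the acetates to 2-{[(2R)-3,3-dimethyloxiran-2-yl]methyl}benzene-1,3-diol F4 (not isolated), whose phenoxide opens the epoxide 5-exo-tet at the secondary carbon with inversion to (2S)-2-(2-hydroxypropan-2-yl)-2,3-dihydro-1-benzofuran-4-ol F5. The formylation conditions of step 2 then give, through (2S)-5-(hydroxymethyl)-2-(2-hydroxypropan-2-yl)-2,3-dihydro-1-benzofuran-4-ol F6 (not isolated), (2S)-4-hydroxy-2-(2-hydroxypropan-2-yl)-2,3-dihydro-1-benzofuran-5-carbaldehyde F7, and methylation as in step 3 gives 9, so that steps 2 to 4 are replaced as well.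

Step 4. Under the aerobic radical conditions the aldehyde may be oxidised (autoxidation to the peracid followed by Dakin-type cleavage) or reduced by the silane. The fallback sets out from 7 and comes back at 9; the carbonyl group is carried through the radical step at the alcohol level. NaBH4 in MeOH at 0 °C gives [(2S)-4-methoxy-2-(prop-1-en-2-yl)-2,3-dihydro-1-benzofuran-5-yl]methanol F8. Mukaiyama hydration as in step 4 gives, through [(2S)-2-(2-hydroperoxypropan-2-yl)-4-methoxy-2,3-dihydro-1-benzofuran-5-yl]methanol F9 (not isolated), 2-[(2S)-5-(hydroxymethyl)-4-methoxy-2,3-dihydro-1-benzofuran-2-yl]propan-2-ol F10. MnO2 in CH2Cl2 oxidises only the benzylic alcohol and gives 9.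

Step 5. With the phenol of 10 ionised, enolate formation is slow, and the electron-rich aldehyde 9 may be lost by Cannizzaro disproportionation or be recovered unchanged. The fallback sets out from 10 and comes back at 12; the ketone is used as its tetrahydropyranyl ether. Dihydropyran and PPTS in CH2Cl2 give 1-[4-(oxan-2-yloxy)phenyl]ethan-1-one F11. Condensation with 9 (KOH, EtOH, rt) gives, through 3-hydroxy-3-[(2S)-2-(2-hydroxypropan-2-yl)-4-methoxy-2,3-dihydro-1-benzofuran-5-yl]-1-[4-(oxan-2-yloxy)phenyl]propan-1-one F12 (not isolated), (2E)-3-[(2S)-2-(2-hydroxypropan-2-yl)-4-methoxy-2,3-dihydro-1-benzofuran-5-yl]-1-[4-(oxan-2-yloxy)phenyl]prop-2-en-1-one F13. PPTS in MeOH at rt removes the acetal without touching the tertiary alcohol and gives 12.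

Further compounds
F1 | step 1 | 2-(3-methylbut-2-en-1-yl)benzene-1,3-diol | CC(C)=CCc1c(O)cccc1O
F2 | step 1 | 2-(3-methylbut-2-en-1-yl)-1,3-phenylene diacetate | CC(C)=CCc1c(OC(C)=O)cccc1OC(C)=O
F3 | step 1 | 2-{[(2R)-3,3-dimethyloxiran-2-yl]methyl}-1,3-phenylene diacetate | CC(=O)Oc1cccc(OC(C)=O)c1C[C@H]1OC1(C)C
F4 | step 1 | 2-{[(2R)-3,3-dimethyloxiran-2-yl]methyl}benzene-1,3-diol (not isolated) | Oc1cccc(O)c1C[C@H]1OC1(C)C
F5 | step 1 | (2S)-2-(2-hydroxypropan-2-yl)-2,3-dihydro-1-benzofuran-4-ol | Oc1cccc2c1C[C@@H](C(C)(C)O)O2
F6 | step 1 | (2S)-5-(hydroxymethyl)-2-(2-hydroxypropan-2-yl)-2,3-dihydro-1-benzofuran-4-ol (not isolated) | OCc1ccc2c(c1O)C[C@@H](C(C)(C)O)O2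
F7 | step 1 | (2S)-4-hydroxy-2-(2-hydroxypropan-2-yl)-2,3-dihydro-1-benzofuran-5-carbaldehyde | O=Cc1ccc2c(c1O)C[C@@H](C(C)(C)O)O2
F8 | step 4 | [(2S)-4-methoxy-2-(prop-1-en-2-yl)-2,3-dihydro-1-benzofuran-5-yl]methanol | COc1c(CO)ccc2c1C[C@@H](C(C)=C)O2
F9 | step 4 | [(2S)-2-(2-hydroperoxypropan-2-yl)-4-methoxy-2,3-dihydro-1-benzofuran-5-yl]methanol (not isolated) | COc1c(CO)ccc2c1C[C@@H](C(C)(C)OO)O2
F10 | step 4 | 2-[(2S)-5-(hydroxymethyl)-4-methoxy-2,3-dihydro-1-benzofuran-2-yl]propan-2-ol | COc1c(CO)ccc2c1C[C@@H](C(C)(C)O)O2
F11 | step 5 | 1-[4-(oxan-2-yloxy)phenyl]ethan-1-one | CC(=O)c1ccc(OC2CCCCO2)cc1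
F12 | step 5 | 3-hydroxy-3-[(2S)-2-(2-hydroxypropan-2-yl)-4-methoxy-2,3-dihydro-1-benzofuran-5-yl]-1-[4-(oxan-2-yloxy)phenyl]propan-1-one (not isolated) | COc1c(C(O)CC(=O)c3ccc(OC4CCCCO4)cc3)ccc2c1C[C@@H](C(C)(C)O)O2
F13 | step 5 | (2E)-3-[(2S)-2-(2-hydroxypropan-2-yl)-4-methoxy-2,3-dihydro-1-benzofuran-5-yl]-1-[4-(oxan-2-yloxy)phenyl]prop-2-en-1-one | COc1c(/C=C/C(=O)c3ccc(OC4CCCCO4)cc3)ccc2c1C[C@@H](C(C)(C)O)O2
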